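**Retrosynthetic overview**
- The target comes from the 2α,3α-diol by regioselective angeloylation of the equatorial 2α-OH.
- Rings A and B form in one iron-hydride radical cascade from an acyclic triene-diol allyl sulfone: H-atom transfer to the isopropenyl group gives the C4 radical, ring A closes first (C4–C5), ring B second (C10–C9), and PhSO2 leaves from C7 to fix C7=C8. The chiral cis-diol at C2/C3 controls C5, C9 and C10.
- The polyene comes from a three-component union (C6–C7 bond and C5=C10 alkene): linalool-derived allyl sulfone anion + vinylphosphonium salt + α-acetoxy ketone, which already carries the C20 acetate.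
- The ketone comes from 2,3-O-isopropylidene-D-erythronolactone (C2, C3 from the chiral pool) via an iodide and nickel-catalysed acylation; the sulfone comes from (R)-linalool (C13) by allylic oxidation.

Assumption: the SMILES encodes the normal-series labdane (2R,3S,5R,9S,10S,13R: 2α-O-angeloyl, 3α-OH, 5α-H, 9α-H, 10β-CH2OAc); labdane numbers are used for these carbons in all intermediates.

**Step 1**
Reactants: 1 (R)-(−)-linalool
Product: 2 (2E,6R)-2,6-dimethylocta-2,7-diene-1,6-diol
Conditions: SeO2 (0.3 equiv), t-BuOOH (2.5 equiv), salicylic acid (0.1 equiv), CH2Cl2, rt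
Reagents that add atoms: tert-butyl hydroperoxide, CC(C)(C)OO
Why: Riley allylic oxidation (ene reaction then [2,3]-sigmatropic shift) oxidises only the (E)-methyl group of the trisubstituted alkene, so the 2E geometry is set by the mechanism and the carbinol centre of linalool is untouched.

**Step 2**
Reactants: 2 (2E,6R)-2,6-dimethylocta-2,7-diene-1,6-diol
Product: 4 (3R,6E)-3,7-dimethyl-8-(phenylsulfonyl)octa-1,6-dien-3-ol, via allylic mesylate 3 (not isolated)
Conditions: MsCl, Et3N, THF, −40 °C; then PhSO2Na, n-Bu4NI (cat.), DMF, 0 °C to rt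
Reagents that add atoms: sodium benzenesulfinate, [Na+].[O-]S(=O)c1ccccc1; methanesulfonyl chloride, CS(=O)(=O)Cl (its atoms stay only in 3)
Why: the primary allylic alcohol is mesylated selectively beside the tertiary one and the soft sulfinate then displaces the mesylate through sulfur by SN2 without allylic transposition, so the E geometry and the carbinol centre are retained (sulfinate S-alkylation).

**Step 3**
Reactants: 5 2,3-O-isopropylidene-D-erythronolactone
Product: 7 [(4R,5S)-2,2-dimethyl-5-(prop-1-en-2-yl)-1,3-dioxolan-4-yl]methanol, via methyl lactol 6 (not isolated)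
Conditions: MeLi (1.05 equiv), THF, −78 °C; then Ph3P=CH2 (2.5 equiv, from Ph3PCH3Br and KOtBu), THF, −78 °C to rt
Reagents that add atoms: methyllithium, [Li]C; methylenetriphenylphosphorane (made in the flask from methyltriphenylphosphonium bromide and KOtBu), C=P(c1ccccc1)(c1ccccc1)c1ccccc1
Why: one equivalent of MeLi stops at the lithium lactolate, whose open keto-alkoxide form undergoes Wittig methylenation at or below room temperature, so both dioxolane stereocentres come unchanged from the chiral pool (they become C2 and C3).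

**Step 4**
Reactants: 7 [(4R,5S)-2,2-dimethyl-5-(prop-1-en-2-yl)-1,3-dioxolan-4-yl]methanol
Product: 8 (4S,5S)-4-(iodomethyl)-2,2-dimethyl-5-(prop-1-en-2-yl)-1,3-dioxolane
Conditions: I2, PPh3, imidazole, CH2Cl2, 0 °C to rt
Reagents that add atoms: iodine, II
Why: Appel-type (Garegg–Samuelsson) iodination replaces the primary hydroxyl by SN2 at the CH2 carbon and touches neither stereocentre (the descriptor change is only a priority change).

**Step 5**
Reactants: 8 (4S,5S)-4-(iodomethyl)-2,2-dimethyl-5-(prop-1-en-2-yl)-1,3-dioxolane; 9 acetoxyacetyl chloride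
Product: 10 3-[(4R,5S)-2,2-dimethyl-5-(prop-1-en-2-yl)-1,3-dioxolan-4-yl]-2-oxopropyl acetate
Conditions: NiCl2(dme) (5 mol%), 4,4'-di-tert-butyl-2,2'-bipyridine (5.5 mol%), Mn powder (3 equiv), DMA, 0 °C to rt
Reagents that add atoms: none
Why: nickel-catalysed reductive cross-electrophile acylation joins the primary iodide through its alkyl radical (which, unlike an organometallic, does not beta-eliminate the dioxolane oxygen) to the acid chloride and gives the alpha-acetoxy ketone directly with no new stereocentre.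

**Step 6**
Reactants: 4 (3R,6E)-3,7-dimethyl-8-(phenylsulfonyl)octa-1,6-dien-3-ol; 11 vinyltriphenylphosphonium bromide; 10 3-[(4R,5S)-2,2-dimethyl-5-(prop-1-en-2-yl)-1,3-dioxolan-4-yl]-2-oxopropyl acetate
Product: 13 (2Z,5RS,6E,10R)-2-{[(4R,5S)-2,2-dimethyl-5-(prop-1-en-2-yl)-1,3-dioxolan-4-yl]methyl}-10-hydroxy-6,10-dimethyl-5-(phenylsulfonyl)dodeca-2,6,11-trien-1-yl acetate, via phosphorus ylide 12 (not isolated)
Conditions: KN(SiMe3)2 (2.05 equiv), THF, −78 °C; add 11, −78 to −20 °C; then 10, −78 °C to rt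
Reagents that add atoms: none
Why: the sulfonyl-stabilised allyl anion adds through its alpha carbon to the vinylphosphonium salt (Schweizer reaction) to give a non-stabilised ylide, whose Wittig olefination of the alpha-oxygenated ketone follows the usual Z preference of such ketones and places CH2OAc cis to the new chain (C5=C10), while the sulfone-bearing C7 forms as a mixture that is erased in step 8.

**Step 7**
Reactants: 13 the acetonide polyene of step 6
Product: 14 (2Z,5RS,6E,10R)-2-[(2R,3S)-2,3-dihydroxy-4-methylpent-4-en-1-yl]-10-hydroxy-6,10-dimethyl-5-(phenylsulfonyl)dodeca-2,6,11-trien-1-yl acetate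
Conditions: PPTS (0.2 equiv), MeOH, 40 °C
Reagents that add atoms: none
Why: the strained cis-4,5-disubstituted dioxolane undergoes acid-catalysed transacetalisation to methanol under conditions mild enough for the tertiary allylic alcohol, the acetate and the allyl sulfone, and no stereocentre is touched.

**Step 8**
Reactants: 14 the triene triol sulfone of step 7
Product: 15 (13R)-2α,3α,13-trihydroxylabda-7,14-dien-20-yl acetate (2R,3S,5R,9S,10S,13R)
Conditions: Fe(acac)3 (0.3 equiv), PhSiH3 (2.5 equiv), EtOH/ethylene glycol (5:1), Ar, 60 °C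
Reagents that add atoms: none
Why: Proposed new method: a trivalent iron hydride made from Fe(acac)3 and PhSiH3 transfers a hydrogen atom to the 1,1-disubstituted isopropenyl group (the fastest acceptor, as in Mukaiyama-type hydrofunctionalisations) to give the tertiary C4 radical, which closes ring A 6-endo on C5 of the Z-trisubstituted alkene through a chair with the C2 hydroxyl equatorial (the other fold puts it 1,3-diaxial to a C4 methyl) and the C3 hydroxyl axial, the tertiary C10 radical then closes ring B 6-endo on C9 of the allyl sulfone through a second chair (trans fusion, CH2OAc axial, C9 chain equatorial), and beta-scission of the PhSO2 radical fixes the alkene at C7=C8 and erases the C7 centre while divalent iron reduces the sulfonyl radical to sulfinate and turns the catalyst over; the closest known reaction types are Fe(acac)3/PhSiH3 hydrogen-atom-transfer radical polyene cyclisations to trans-decalins, Cp2TiCl-mediated epoxypolyene radical bicyclisations and radical addition-fragmentation of allyl sulfones.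

**Step 9**
Reactants: 15 (13R)-2α,3α,13-trihydroxylabda-7,14-dien-20-yl acetate; 16 angelic acid [(Z)-2-methylbut-2-enoic acid]
Product: 18 (13R)-20-acetoxy-3α,13-dihydroxylabda-7,14-dien-2α-yl (Z)-2-methylbut-2-enoate (CNP0171655.1), via mixed anhydride 17 (not isolated)
Conditions: 16, 2,4,6-trichlorobenzoyl chloride, Et3N, toluene, rt; then 15, toluene, 75 °C
Reagents that add atoms: 2,4,6-trichlorobenzoyl chloride, O=C(Cl)c1c(Cl)cc(Cl)cc1Cl (its atoms stay only in 17)
Why: Yamaguchi esterification through the mixed anhydride without DMAP avoids angelate-to-tiglate isomerisation and acylates only the equatorial C2 hydroxyl, because the axial C3 hydroxyl is flanked by the gem-dimethyl carbon and the C13 hydroxyl is tertiary.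

**Compound list**
1 | (R)-(−)-linalool, (3R)-3,7-dimethylocta-1,6-dien-3-ol | C=C[C@](C)(O)CCC=C(C)C | starting material
2 | (2E,6R)-2,6-dimethylocta-2,7-diene-1,6-diol | C=C[C@](C)(O)CC/C=C(\C)CO | intermediate
3 | (2E,6R)-6-hydroxy-2,6-dimethylocta-2,7-dien-1-yl methanesulfonate | C=C[C@](C)(O)CC/C=C(\C)COS(C)(=O)=O | intermediate
4 | (3R,6E)-3,7-dimethyl-8-(phenylsulfonyl)octa-1,6-dien-3-ol | C=C[C@](C)(O)CC/C=C(\C)CS(=O)(=O)c1ccccc1 | intermediate
5 | 2,3-O-isopropylidene-D-erythronolactone, (3aR,6aR)-2,2-dimethyldihydrofuro[3,4-d][1,3]dioxol-4(3aH)-one | O=C1[C@H](OC2(C)C)[C@H](O2)CO1 | starting material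
6 | (3aR,6aR)-2,2,4-trimethyltetrahydrofuro[3,4-d][1,3]dioxol-4-ol (methyl lactol, anomer mixture, lithium alkoxide in the flask) | CC1(O)[C@H](OC2(C)C)[C@H](O2)CO1 | intermediate
7 | [(4R,5S)-2,2-dimethyl-5-(prop-1-en-2-yl)-1,3-dioxolan-4-yl]methanol | C=C(C)[C@H](OC1(C)C)[C@H](O1)CO | intermediate
8 | (4S,5S)-4-(iodomethyl)-2,2-dimethyl-5-(prop-1-en-2-yl)-1,3-dioxolane | C=C(C)[C@H](OC1(C)C)[C@H](O1)CI | intermediate
9 | acetoxyacetyl chloride | CC(=O)OCC(=O)Cl | starting material
10 | 3-[(4R,5S)-2,2-dimethyl-5-(prop-1-en-2-yl)-1,3-dioxolan-4-yl]-2-oxopropyl acetate | C=C(C)[C@H](OC1(C)C)[C@H](O1)CC(=O)COC(C)=O | intermediate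
11 | vinyltriphenylphosphonium bromide | C=C[P+](c1ccccc1)(c1ccccc1)c1ccccc1.[Br-] | starting material
12 | potassium (3R,6E)-3,7-dimethyl-8-(phenylsulfonyl)-10-(triphenylphosphoranylidene)deca-1,6-dien-3-olate (8RS) | C=C[C@](C)([O-])CC/C=C(\C)C(CC=P(c1ccccc1)(c1ccccc1)c1ccccc1)S(=O)(=O)c1ccccc1.[K+] | intermediate
13 | (2Z,5RS,6E,10R)-2-{[(4R,5S)-2,2-dimethyl-5-(prop-1-en-2-yl)-1,3-dioxolan-4-yl]methyl}-10-hydroxy-6,10-dimethyl-5-(phenylsulfonyl)dodeca-2,6,11-trien-1-yl acetate | C=C(C)[C@H](OC1(C)C)[C@H](O1)C/C(COC(C)=O)=C/CC(S(=O)(=O)c1ccccc1)/C(C)=C/CC[C@@](C)(O)C=C | intermediate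
14 | (2Z,5RS,6E,10R)-2-[(2R,3S)-2,3-dihydroxy-4-methylpent-4-en-1-yl]-10-hydroxy-6,10-dimethyl-5-(phenylsulfonyl)dodeca-2,6,11-trien-1-yl acetate | C=C(C)[C@H](O)[C@H](O)C/C(COC(C)=O)=C/CC(S(=O)(=O)c1ccccc1)/C(C)=C/CC[C@@](C)(O)C=C | intermediate
15 | (13R)-2α,3α,13-trihydroxylabda-7,14-dien-20-yl acetate (2R,3S,5R,9S,10S,13R) | C=C[C@](C)(O)CC[C@H]1C(C)=CC[C@H]2C(C)(C)[C@H](O)[C@H](O)C[C@]12COC(C)=O | intermediate
16 | angelic acid, (Z)-2-methylbut-2-enoic acid | C/C=C(/C)C(=O)O | starting material
17 | (Z)-2-methylbut-2-enoic 2,4,6-trichlorobenzoic anhydride | C/C=C(/C)C(=O)OC(=O)c1c(Cl)cc(Cl)cc1Cl | intermediate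
18 | (13R)-20-acetoxy-3α,13-dihydroxylabda-7,14-dien-2α-yl (Z)-2-methylbut-2-enoate (2R,3S,5R,9S,10S,13R) | C=C[C@](C)(O)CC[C@H]1C(C)=CC[C@H]2C(C)(C)[C@H](O)[C@H](OC(=O)/C(C)=C\C)C[C@]12COC(C)=O | target

**Totals**
Total step count: 9. Longest linear sequence: 7 steps (steps 3 to 9, from 5).

**Three steps most likely to fail**

Step 8, the radical bicyclisation. The risks are hydrogen-atom transfer to one of the other alkenes, reduction of the C4 or C10 radical before it cyclises, a sulfonyl-radical-induced 1,3-shift of the allyl sulfone, and weaker control by the free diol than assumed. The fallback sets out from 13, leaves out the hydrolysis and runs the same iron-hydride cascade on the rigid cis-fused dioxolane, which gives (13R)-13-hydroxy-2α,3α-(isopropylidenedioxy)labda-7,14-dien-20-yl acetate F4. Hydrolysis of F4 with CeCl3·7H2O and oxalic acid in MeCN then comes back to the route at 15.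

Step 6, the three-component union. The risks are enolisation or beta-elimination of the alpha-acetoxy ketone by the ylide, attack on the acetate, addition of the alkoxide to the phosphonium salt, and incomplete Z selectivity with an acyloxy rather than an alkoxy ketone. The fallback sets out from 8, which is coupled under the nickel conditions of step 5 with (tert-butyldimethylsilyloxy)acetyl chloride to give 1-(tert-butyldimethylsilyloxy)-3-[(4R,5S)-2,2-dimethyl-5-(prop-1-en-2-yl)-1,3-dioxolan-4-yl]propan-2-one F1, the classical alpha-silyloxy ketone for Z-selective Wittig reactions. The same union with 4 and 11 gives (2Z,5RS,6E,10R)-1-(tert-butyldimethylsilyloxy)-2-{[(4R,5S)-2,2-dimethyl-5-(prop-1-en-2-yl)-1,3-dioxolan-4-yl]methyl}-6,10-dimethyl-5-(phenylsulfonyl)dodeca-2,6,11-trien-10-ol F2. Bu4NF frees (2Z,5RS,6E,10R)-2-{[(4R,5S)-2,2-dimethyl-5-(prop-1-en-2-yl)-1,3-dioxolan-4-yl]methyl}-6,10-dimethyl-5-(phenylsulfonyl)dodeca-2,6,11-triene-1,10-diol F3, and acetylation of its primary hydroxyl (Ac2O, pyridine, 0 °C) comes back to the route at 13.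

Step 9, the angeloylation. The risks are isomerisation to the tiglate, acylation at O3 and acyl migration at 75 °C. The fallback sets out from 15, which is acylated at O2 with 2-(diphenoxyphosphoryl)propanoic acid (DCC, DMAP, CH2Cl2) to give (13R)-20-acetoxy-3α,13-dihydroxylabda-7,14-dien-2α-yl 2-(diphenoxyphosphoryl)propanoate F5. The angelate double bond is then built on the substrate by a Z-selective Ando-type Horner–Wadsworth–Emmons reaction of F5 with acetaldehyde (NaI, DBU, THF, 0 °C), which comes back to the route at 18.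

**Further compounds**
F1 | step 6 | 1-(tert-butyldimethylsilyloxy)-3-[(4R,5S)-2,2-dimethyl-5-(prop-1-en-2-yl)-1,3-dioxolan-4-yl]propan-2-one | C=C(C)[C@H](OC1(C)C)[C@H](O1)CC(=O)CO[Si](C)(C)C(C)(C)C
F2 | step 6 | (2Z,5RS,6E,10R)-1-(tert-butyldimethylsilyloxy)-2-{[(4R,5S)-2,2-dimethyl-5-(prop-1-en-2-yl)-1,3-dioxolan-4-yl]methyl}-6,10-dimethyl-5-(phenylsulfonyl)dodeca-2,6,11-trien-10-ol | C=C(C)[C@H](OC1(C)C)[C@H](O1)C/C(CO[Si](C)(C)C(C)(C)C)=C/CC(S(=O)(=O)c1ccccc1)/C(C)=C/CC[C@@](C)(O)C=C
F3 | step 6 | (2Z,5RS,6E,10R)-2-{[(4R,5S)-2,2-dimethyl-5-(prop-1-en-2-yl)-1,3-dioxolan-4-yl]methyl}-6,10-dimethyl-5-(phenylsulfonyl)dodeca-2,6,11-triene-1,10-diol | C=C(C)[C@H](OC1(C)C)[C@H](O1)C/C(CO)=C/CC(S(=O)(=O)c1ccccc1)/C(C)=C/CC[C@@](C)(O)C=C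
F4 | step 8 | (13R)-13-hydroxy-2α,3α-(isopropylidenedioxy)labda-7,14-dien-20-yl acetate | C=C[C@](C)(O)CC[C@H]1C(C)=CC[C@H]2C(C)(C)[C@H](OC3(C)C)[C@H](O3)C[C@]12COC(C)=O
F5 | step 9 | (13R)-20-acetoxy-3α,13-dihydroxylabda-7,14-dien-2α-yl 2-(diphenoxyphosphoryl)propanoate | C=C[C@](C)(O)CC[C@H]1C(C)=CC[C@H]2C(C)(C)[C@H](O)[C@H](OC(=O)C(C)P(=O)(Oc3ccccc3)Oc3ccccc3)C[C@]12COC(C)=O
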